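**Plan**

- The target is an achiral isoflavone. C4 is a ketone carbon on ring A, C3 carries ring B, and C3 is tied to the ring A oxygen O1 through C2. A ring A aldehyde (future C4) whose ortho oxygen carries a CH2–C(=O)–aryl arm (C2 and C3) can therefore close ring C by acyl-anion addition to that ketone.
- Retrosynthetic cuts, in order: the three MOM ethers; the C2=C3 double bond (back to a C3 carbinol); the C3–C4 bond of ring C; the O1–C2 ether bond (phenol plus α-bromo ketone); on ring A the prenyl alkene (cross-metathesis) and the C8–allyl bond (Claisen shift); on ring B the O–C and C–C bonds of its fused pyran ring (propargyl ether rearrangement).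
- Forward: aldehyde 7 (ring A, four steps) and bromo ketone 15 (ring B with its pyran ring, four steps) are made separately. The pyran ring arises first, then the O1–C2 ether, then ring C, then the C2=C3 bond and the free phenols.
- Stereochemistry: the target has no stereocentre. C3 becomes a racemic carbinol centre in step 10 and is made trigonal again in step 11. The C8 position of the prenyl group is fixed by the Claisen shift next to the phenol that later becomes O1.

Key step: step 10

Remark: 12 and 14 are the only intermediates treated as compounds in their own right; tautomers, catalyst adducts and reagent esters that exist only within a single transformation are covered by the mechanism given in the Why line.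

**Route**

Step 1
Reactants: 1 2,4,6-trihydroxybenzaldehyde
Product: 2 2-hydroxy-4,6-bis(methoxymethoxy)benzaldehyde
Conditions: MOMCl (2.2 equiv), i-Pr2NEt, CH2Cl2, 0 °C → rt
Reagents that add atoms: chloromethyl methyl ether, COCCl
Why: Base-mediated O-alkylation (Williamson-type acetal ether formation) should take the para hydroxyl and one of the two equivalent ortho hydroxyls, after which the last hydroxyl is held in a hydrogen bond to the aldehyde and stays free.

Step 2
Reactants: 2 2-hydroxy-4,6-bis(methoxymethoxy)benzaldehyde; 3 allyl bromide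
Product: 4 2-(allyloxy)-4,6-bis(methoxymethoxy)benzaldehyde
Conditions: K2CO3, DMF, 50 °C
Reagents that add atoms: none
Why: Williamson ether synthesis at the only free phenol, with a polar solvent and mild heating to overcome the hydrogen bond to the aldehyde.

Step 3
Reactants: 4 2-(allyloxy)-4,6-bis(methoxymethoxy)benzaldehyde
Product: 5 3-allyl-2-hydroxy-4,6-bis(methoxymethoxy)benzaldehyde
Conditions: PhNEt2, 190 °C, sealed tube
Reagents that add atoms: none
Why: Aromatic Claisen rearrangement ([3,3] shift, then tautomerisation) can deliver the allyl group only to C3, because the other ortho position carries the formyl group; the basic solvent protects the MOM acetals.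

Step 4
Reactants: 5 3-allyl-2-hydroxy-4,6-bis(methoxymethoxy)benzaldehyde; 6 2-methylbut-2-ene
Product: 7 2-hydroxy-4,6-bis(methoxymethoxy)-3-(3-methylbut-2-en-1-yl)benzaldehyde
Conditions: second-generation Grubbs catalyst RuCl2(=CHPh)(PCy3)(H2IMes) (5 mol%), 2-methylbut-2-ene (large excess), CH2Cl2, 40 °C
Reagents that add atoms: none
Why: Olefin cross-metathesis of the terminal allyl alkene with excess 2-methylbut-2-ene should exchange the CH2 terminus for an isopropylidene group, a standard allyl-to-prenyl conversion that tolerates phenols and aldehydes.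

Step 5
Reactants: 8 2,4-dihydroxyacetophenone
Product: 9 1-[2-hydroxy-4-(methoxymethoxy)phenyl]ethan-1-one
Conditions: MOMCl (1.1 equiv), K2CO3, acetone, rt
Reagents that add atoms: chloromethyl methyl ether, COCCl
Why: Selective Williamson-type O-alkylation of the 4-hydroxyl, since the 2-hydroxyl is deactivated by its hydrogen bond to the acetyl group.

Step 6
Reactants: 9 1-[2-hydroxy-4-(methoxymethoxy)phenyl]ethan-1-one; 10 3-chloro-3-methylbut-1-yne
Product: 11 1-[4-(methoxymethoxy)-2-(2-methylbut-3-yn-2-yloxy)phenyl]ethan-1-one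
Conditions: CuCl2·2H2O (1 mol%), DBU, MeCN, 0 °C → rt
Reagents that add atoms: none
Why: Copper-catalysed propargylic etherification (substitution through a copper acetylide) places the 1,1-dimethylpropargyl group on the only free phenol, the oxygen ortho to the acetyl group, which decides the later ring fusion.

Step 7
Reactants: 11 1-[4-(methoxymethoxy)-2-(2-methylbut-3-yn-2-yloxy)phenyl]ethan-1-one
Product: 13 1-[5-(methoxymethoxy)-2,2-dimethyl-2H-chromen-8-yl]ethan-1-one, via allenylphenol 12 (not isolated)
Conditions: PhNEt2, 180 °C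
Reagents that add atoms: none
Why: Aryl propargyl ether Claisen rearrangement gives 12 at the only free ortho carbon (the other carries the acetyl group), and a [1,5]-hydrogen shift followed by oxa-6π electrocyclisation closes the 2,2-dimethylpyran ring onto the same oxygen.

Step 8
Reactants: 13 1-[5-(methoxymethoxy)-2,2-dimethyl-2H-chromen-8-yl]ethan-1-one
Product: 15 2-bromo-1-[5-(methoxymethoxy)-2,2-dimethyl-2H-chromen-8-yl]ethan-1-one, via silyl enol ether 14 (not isolated)
Conditions: LiN(SiMe3)2, Me3SiCl, THF, −78 °C; crude 14, NBS, NaHCO3, THF, −78 → 0 °C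
Reagents that add atoms: N-bromosuccinimide, O=C1CCC(=O)N1Br; chlorotrimethylsilane, C[Si](C)(C)Cl (silyl group of 14 only)
Why: Kinetic enolisation with silyl trapping, then electrophilic bromination of the silyl enol ether, should give the mono-α-bromo ketone without free HBr, so that the MOM acetal and the chromene double bond are spared.

Step 9
Reactants: 7 2-hydroxy-4,6-bis(methoxymethoxy)-3-(3-methylbut-2-en-1-yl)benzaldehyde; 15 2-bromo-1-[5-(methoxymethoxy)-2,2-dimethyl-2H-chromen-8-yl]ethan-1-one
Product: 16 2-{2-[5-(methoxymethoxy)-2,2-dimethyl-2H-chromen-8-yl]-2-oxoethoxy}-4,6-bis(methoxymethoxy)-3-(3-methylbut-2-en-1-yl)benzaldehyde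
Conditions: K2CO3, DMF, 0 °C → rt
Reagents that add atoms: none
Why: Williamson etherification (SN2 at the activated α-halo ketone) by the only free phenol of 7, which lies between the formyl and prenyl groups, run at or below room temperature to hold back aldol condensation of the product.

Step 10
Reactants: 16 2-{2-[5-(methoxymethoxy)-2,2-dimethyl-2H-chromen-8-yl]-2-oxoethoxy}-4,6-bis(methoxymethoxy)-3-(3-methylbut-2-en-1-yl)benzaldehyde
Product: 17 racemic 3-hydroxy-5,7-bis(methoxymethoxy)-3-[5-(methoxymethoxy)-2,2-dimethyl-2H-chromen-8-yl]-8-(3-methylbut-2-en-1-yl)chroman-4-one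
Conditions: 2-(pentafluorophenyl)-6,7-dihydro-5H-pyrrolo[2,1-c][1,2,4]triazol-2-ium tetrafluoroborate (15 mol%), DBU (15 mol%), THF (0.05 M), rt → 40 °C, argon
Reagents that add atoms: none
Why: DBU deprotonates the triazolium salt to the carbene, which adds to the aldehyde carbon of 16 (future C4); proton transfer gives the nucleophilic enaminol (Breslow intermediate), whose carbon attacks the tethered aryl ketone carbon (future C3), and collapse of the adduct releases the carbene and the α-hydroxy ketone 17. The closest known reaction type is the N-heterocyclic-carbene-catalysed intramolecular crossed aldehyde–ketone benzoin reaction of 2-(2-aryl-2-oxoethoxy)benzaldehydes to 3-aryl-3-hydroxychroman-4-ones. Ring C closes in the 6-exo-trig mode: the ketone carbon lies in the new ring (C4, C4a, C8a, O1, C2, C3) and its oxygen outside it. The new stereocentre C3 is formed without control because the catalyst is achiral, so 17 should be racemic, which does not matter because C3 becomes trigonal in step 11. The step needs the aldehyde and not the ketone to act as acyl donor, ring closure to outrun aldehyde dimerisation, and carbene catalysis to outrun base-induced aldol closure of the C2 methylene onto the aldehyde; only the aldehyde has the C–H needed for the enaminol, the doubly ortho-oxygenated aldehyde is too crowded to dimerise while the ketone is held within reach by the short tether, and the base is limited to the catalyst loading.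

Step 11
Reactants: 17 racemic 3-hydroxy-5,7-bis(methoxymethoxy)-3-[5-(methoxymethoxy)-2,2-dimethyl-2H-chromen-8-yl]-8-(3-methylbut-2-en-1-yl)chroman-4-one
Product: 18 5,7-bis(methoxymethoxy)-3-[5-(methoxymethoxy)-2,2-dimethyl-2H-chromen-8-yl]-8-(3-methylbut-2-en-1-yl)-4H-chromen-4-one
Conditions: Burgess reagent (methyl N-(triethylammoniosulfonyl)carbamate), toluene, 70 °C
Reagents that add atoms: none
Why: Burgess dehydration (O-sulfonylation of the tertiary alcohol, then intramolecular syn-elimination) can only form the C2=C3 bond, because C2 holds the only β-hydrogens, and the neutral conditions spare the MOM ethers, the prenyl group and the chromene.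

Step 12
Reactants: 18 5,7-bis(methoxymethoxy)-3-[5-(methoxymethoxy)-2,2-dimethyl-2H-chromen-8-yl]-8-(3-methylbut-2-en-1-yl)-4H-chromen-4-one
Product: 19 5,7-dihydroxy-3-(5-hydroxy-2,2-dimethyl-2H-chromen-8-yl)-8-(3-methylbut-2-en-1-yl)-4H-chromen-4-one
Conditions: HCl (3 M in MeOH), MeOH–THF, 45 °C
Reagents that add atoms: none
Why: Acid-catalysed acetal methanolysis should remove all three MOM ethers, and dilute methanolic acid at moderate temperature is chosen so that the prenyl group is not cyclised onto the 7-hydroxyl and the chromene is not solvated.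

**Compound list**

1 | 2,4,6-trihydroxybenzaldehyde | O=Cc1c(O)cc(O)cc1O | starting material
2 | 2-hydroxy-4,6-bis(methoxymethoxy)benzaldehyde | O=Cc1c(O)cc(OCOC)cc1OCOC | intermediate
3 | allyl bromide (3-bromoprop-1-ene) | C=CCBr | starting material
4 | 2-(allyloxy)-4,6-bis(methoxymethoxy)benzaldehyde | O=Cc1c(OCC=C)cc(OCOC)cc1OCOC | intermediate
5 | 3-allyl-2-hydroxy-4,6-bis(methoxymethoxy)benzaldehyde | O=Cc1c(O)c(CC=C)c(OCOC)cc1OCOC | intermediate
6 | 2-methylbut-2-ene | CC=C(C)C | starting material
7 | 2-hydroxy-4,6-bis(methoxymethoxy)-3-(3-methylbut-2-en-1-yl)benzaldehyde | O=Cc1c(O)c(CC=C(C)C)c(OCOC)cc1OCOC | intermediate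
8 | 2,4-dihydroxyacetophenone | CC(=O)c1ccc(O)cc1O | starting material
9 | 1-[2-hydroxy-4-(methoxymethoxy)phenyl]ethan-1-one | CC(=O)c1ccc(OCOC)cc1O | intermediate
10 | 3-chloro-3-methylbut-1-yne | CC(C)(Cl)C#C | starting material
11 | 1-[4-(methoxymethoxy)-2-(2-methylbut-3-yn-2-yloxy)phenyl]ethan-1-one | CC(=O)c1ccc(OCOC)cc1OC(C)(C)C#C | intermediate
12 | 1-[2-hydroxy-4-(methoxymethoxy)-3-(3-methylbuta-1,2-dien-1-yl)phenyl]ethan-1-one | CC(=O)c1ccc(OCOC)c(C=C=C(C)C)c1O | intermediate (not isolated)
13 | 1-[5-(methoxymethoxy)-2,2-dimethyl-2H-chromen-8-yl]ethan-1-one | CC(=O)c1ccc(OCOC)c2c1OC(C)(C)C=C2 | intermediate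
14 | {1-[5-(methoxymethoxy)-2,2-dimethyl-2H-chromen-8-yl]ethenyl}oxy(trimethyl)silane | C=C(O[Si](C)(C)C)c1ccc(OCOC)c2c1OC(C)(C)C=C2 | intermediate (not isolated)
15 | 2-bromo-1-[5-(methoxymethoxy)-2,2-dimethyl-2H-chromen-8-yl]ethan-1-one | O=C(CBr)c1ccc(OCOC)c2c1OC(C)(C)C=C2 | intermediate
16 | 2-{2-[5-(methoxymethoxy)-2,2-dimethyl-2H-chromen-8-yl]-2-oxoethoxy}-4,6-bis(methoxymethoxy)-3-(3-methylbut-2-en-1-yl)benzaldehyde | O=Cc1c(OCC(=O)c2ccc(OCOC)c3c2OC(C)(C)C=C3)c(CC=C(C)C)c(OCOC)cc1OCOC | intermediate
17 | racemic 3-hydroxy-5,7-bis(methoxymethoxy)-3-[5-(methoxymethoxy)-2,2-dimethyl-2H-chromen-8-yl]-8-(3-methylbut-2-en-1-yl)chroman-4-one | CC(C)=CCc1c(OCOC)cc(OCOC)c2c1OCC(O)(c1ccc(OCOC)c3c1OC(C)(C)C=C3)C2=O | intermediate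
18 | 5,7-bis(methoxymethoxy)-3-[5-(methoxymethoxy)-2,2-dimethyl-2H-chromen-8-yl]-8-(3-methylbut-2-en-1-yl)-4H-chromen-4-one | CC(C)=CCc1c(OCOC)cc(OCOC)c2c(=O)c(-c3ccc(OCOC)c4c3OC(C)(C)C=C4)coc12 | intermediate
19 | 5,7-dihydroxy-3-(5-hydroxy-2,2-dimethyl-2H-chromen-8-yl)-8-(3-methylbut-2-en-1-yl)-4H-chromen-4-one | CC(C)=CCc1c(O)cc(O)c2c(=O)c(-c3ccc(O)c4c3OC(C)(C)C=C4)coc12 | target

**Step count and risks**

Total step count: 12. Longest linear sequence: 8 (steps 1–4 or steps 5–8, followed by steps 9–12).

Steps most likely to fail: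

1. Step 10. Carbene addition to the doubly ortho-oxygenated, electron-rich aldehyde may be too slow, so that base-induced aldol closure of the C2 methylene onto the aldehyde, or simple non-reaction, takes over. The fallback sets out from 13 and 7, comes back at 18, and makes the C3–C4 bond between the fragments before ring C is closed. Ketone 13 is converted (KN(SiMe3)2, PhNTf2, THF, −78 °C) into 1-[5-(methoxymethoxy)-2,2-dimethyl-2H-chromen-8-yl]ethenyl trifluoromethanesulfonate F1. A Nozaki–Hiyama–Kishi reaction of F1 with aldehyde 7 (CrCl2 in excess, NiCl2 cat., DMF, rt) should give racemic 2-{1-hydroxy-2-[5-(methoxymethoxy)-2,2-dimethyl-2H-chromen-8-yl]prop-2-en-1-yl}-3,5-bis(methoxymethoxy)-6-(3-methylbut-2-en-1-yl)phenol F2. MnO2 in CH2Cl2 oxidises the benzylic allylic alcohol to 1-[2-hydroxy-4,6-bis(methoxymethoxy)-3-(3-methylbut-2-en-1-yl)phenyl]-2-[5-(methoxymethoxy)-2,2-dimethyl-2H-chromen-8-yl]prop-2-en-1-one F3, which is not isolated: brief exposure to K2CO3 in MeOH lets the ortho phenol add in a 6-endo oxa-Michael closure to racemic 5,7-bis(methoxymethoxy)-3-[5-(methoxymethoxy)-2,2-dimethyl-2H-chromen-8-yl]-8-(3-methylbut-2-en-1-yl)chroman-4-one F4. Its potassium enolate (KN(SiMe3)2, THF, −78 °C) is brominated with NBS to racemic 3-bromo-5,7-bis(methoxymethoxy)-3-[5-(methoxymethoxy)-2,2-dimethyl-2H-chromen-8-yl]-8-(3-methylbut-2-en-1-yl)chroman-4-one F5, which is not isolated either, and DBU removes HBr across C2–C3 to give 18.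

2. Step 6. The hydrogen-bonded phenoxide next to the acetyl group may attack the tertiary propargylic electrophile too slowly, so that loss of HCl from 10 uses up the reagent. The fallback sets out from 9 and comes back at 13; it builds the pyran ring by condensation in place of etherification and rearrangement. Phenol 9 is heated with 3-methylbut-2-enal and catalytic ethylenediammonium diacetate in xylene at 140 °C (or in pyridine at the same temperature). Aldol-type attack of C3 on the enal, loss of water to the ortho-quinone methide and oxa-6π electrocyclisation can use only the one free phenol, so the same chromene 13 should result. Water is the only by-product and no new compound arises (F0).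

3. Step 9. Alkylation of the flanked, chelated phenoxide may be slow enough for base-induced intramolecular aldol condensation of the product (benzofuran formation) to overtake it. The fallback sets out from 15 and 7 and comes back at 16; it forms the O1–C2 bond without base. Bromo ketone 15 is heated with HCO2Na in ethanol, which gives 2-[5-(methoxymethoxy)-2,2-dimethyl-2H-chromen-8-yl]-2-oxoethyl formate F6 (not isolated); ethanolysis in the same flask gives 2-hydroxy-1-[5-(methoxymethoxy)-2,2-dimethyl-2H-chromen-8-yl]ethan-1-one F7. A Mitsunobu reaction of F7 with phenol 7 (PPh3, diisopropyl azodicarboxylate, THF, 0 °C → rt) should give 16 under neutral conditions.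

**Further compounds**

F1 | step 10 | 1-[5-(methoxymethoxy)-2,2-dimethyl-2H-chromen-8-yl]ethenyl trifluoromethanesulfonate | C=C(OS(=O)(=O)C(F)(F)F)c1ccc(OCOC)c2c1OC(C)(C)C=C2
F2 | step 10 | racemic 2-{1-hydroxy-2-[5-(methoxymethoxy)-2,2-dimethyl-2H-chromen-8-yl]prop-2-en-1-yl}-3,5-bis(methoxymethoxy)-6-(3-methylbut-2-en-1-yl)phenol | C=C(c1ccc(OCOC)c2c1OC(C)(C)C=C2)C(O)c1c(O)c(CC=C(C)C)c(OCOC)cc1OCOC
F3 | step 10 | 1-[2-hydroxy-4,6-bis(methoxymethoxy)-3-(3-methylbut-2-en-1-yl)phenyl]-2-[5-(methoxymethoxy)-2,2-dimethyl-2H-chromen-8-yl]prop-2-en-1-one | C=C(c1ccc(OCOC)c2c1OC(C)(C)C=C2)C(=O)c1c(O)c(CC=C(C)C)c(OCOC)cc1OCOC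
F4 | step 10 | racemic 5,7-bis(methoxymethoxy)-3-[5-(methoxymethoxy)-2,2-dimethyl-2H-chromen-8-yl]-8-(3-methylbut-2-en-1-yl)chroman-4-one | CC(C)=CCc1c(OCOC)cc(OCOC)c2c1OCC(c1ccc(OCOC)c3c1OC(C)(C)C=C3)C2=O
F5 | step 10 | racemic 3-bromo-5,7-bis(methoxymethoxy)-3-[5-(methoxymethoxy)-2,2-dimethyl-2H-chromen-8-yl]-8-(3-methylbut-2-en-1-yl)chroman-4-one | CC(C)=CCc1c(OCOC)cc(OCOC)c2c1OCC(Br)(c1ccc(OCOC)c3c1OC(C)(C)C=C3)C2=O
F0 | step 6 | none | none
F6 | step 9 | 2-[5-(methoxymethoxy)-2,2-dimethyl-2H-chromen-8-yl]-2-oxoethyl formate | O=COCC(=O)c1ccc(OCOC)c2c1OC(C)(C)C=C2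
F7 | step 9 | 2-hydroxy-1-[5-(methoxymethoxy)-2,2-dimethyl-2H-chromen-8-yl]ethan-1-one | O=C(CO)c1ccc(OCOC)c2c1OC(C)(C)C=C2
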